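Which recipe holds more E after 3.0 min at 25 °C, alder or elm?

common to all: X 1.5 M
- Monday's: J 0.99 M; L 0.15 M; temperature 20 °C; run made earlier
- Wednesday's: J 1.2 M; L 0.15 M; temperature 31 °C; run made earlier
- Tuesday's: J 1.1 M; L 0.15 M; temperature 20 °C; run made earlier
- alder: J 1.50 M; L 0.150 M; temperature 25 °C; time 3.0 min
- elm: J 1.00 M; L 0.150 M; temperature 25 °C; time 3.0 min

| run | time / min | E / % | X / % |
|---|---|---|---|
| Monday's | 0.250 | 7.9 | 91.5 |
| Monday's | 0.417 | 11.7 | 87.6 |
| Monday's | 0.833 | 20.5 | 78.0 |
| Monday's | 1.50 | 28.7 | 68.9 |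
| Monday's | 3.00 | 35.7 | 58.0 |
| Wednesday's | 0.667 | 29.3 | 65.8 |
| Wednesday's | 1.33 | 35.0 | 53.0 |
| Wednesday's | 2.00 | 34.7 | 45.5 |
| Wednesday's | 2.50 | 33.0 | 43.0 |
| Wednesday's | 3.00 | 30.6 | 39.3 |
| Tuesday's | 0.250 | 8.6 | 90.7 |
| Tuesday's | 0.833 | 23.0 | 77.1 |
| Tuesday's | 1.33 | 29.6 | 67.7 |
| Tuesday's | 2.00 | 35.7 | 60.3 |
| Tuesday's | 3.00 | 39.8 | 52.9 |

(scatter of a reading: 0.5 percentage points)

- the winner by amount of E, in percent of the X charged; "neither" if no more than 2 percentage points parts them (alder / elm / neither)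
- how much E is there at the end, in percent of the X charged: alder
- how much E is there at the end, in percent of the X charged: elm

- candidate steps: E -> Q; J + L -> D; X + J -> E + G

Among the candidate steps, X + J → E + G makes E, J + L → D takes J one for one with L, and E → Q loses E. Elm has 56.7% and alder 90.0% of what I call free J, the charge of J less the charge of L as a share of the X charged. On this count J is the limiting reagent in both flasks, since free J is short of the X charged.

The last readings give E per free J as 0.638 on Monday and 0.628 on Tuesday, both at 20 °C, and 0.437 on Wednesday at 31 °C. Taking the middle of Tuesday's and Wednesday's values, 0.533, for 25 °C, I reckon 48.0% E for alder and 30.2% for elm, so alder leads by 18 percentage points.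

The forecast also picks alder, with 47.5% and 34.5%, an elm figure above mine: “Elm is limited by J”.

The flask gives alder, with 47.5% against 33.9%.

    E → Q (k = 0.00270 s⁻¹, Ea = 90.0 kJ mol⁻¹)
    J + L → D (k = 0.0284 M⁻¹ s⁻¹, Ea = 71.0 kJ mol⁻¹)
    X + J → E + G (k = 0.00871 M⁻¹ s⁻¹, Ea = 46.0 kJ mol⁻¹)
    (constants at 25 °C)

E per free J comes out at 0.528 in alder and 0.598 in elm. A neighbour of elm charged with 0.60 M of X has free J of 142%, so on this count X is now the one that falls short. Counting the whole X charged as available, I reckon 53.3% E. That neighbour gives 46.9% E, with 36.5% of its X left.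

All runs come from a simulation with constants of no real substance, noise included.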